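The tetrahydrofuran ring (O1, C2–C5) is cut at O1–C2 and C3–C4, which divides the lignan into its two C6–C3 halves. The feature used is that benzylic C2 lies β to C9 whereas C4 bears the aroyl carbon C7' directly. An enal delivers C2, C3 and C9, and a γ-hydroxy α-aryl nitroalkene delivers O1, C5, C4 and C7', with nitro as the masked carbonyl. One aminocatalytic oxa-Michael/Michael domino makes both bonds, closes the ring and sets C2, C3 and C4 all-trans. Its precursors are O-benzylconiferaldehyde 11 and the free allylic alcohol 9, (E)-HOCH2CH=C(NO2)Ar. Reduction, buffered Nef reaction and hydrogenolysis complete the route.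

Key step: step 6

**Remarks**
- **Numbering:** O1, C2 (guaiacyl), C3 (bears C9H2OH), C4 (bears C7'), C5. The target is (2S,3R,4S), that is 2,3-trans-3,4-trans. CIP letters at C3 and C4 change along the route because substituent priorities change. The spatial arrangement does not.
- **Assumption:** C7' of 14 and 15 is expected as an epimer mixture and is written without a descriptor, since it becomes sp2 in step 8.
- **Catalyst:** 2S requires the (S)-catalyst, (S)-2-[diphenyl(trimethylsilyloxy)methyl]pyrrolidine, C[Si](C)(C)OC(c1ccccc1)(c1ccccc1)[C@@H]1CCCN1.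
- **Nitroalkene geometry:** 9 is drawn E (CH2OH trans to NO2, twisted aryl cis), the isomer expected under equilibrating conditions. The secondary amine interconverts the isomers by reversible addition, so geometry should not matter.
- **Glycolaldehyde is used as its O-TBS ether:** the nitro aldol then has a single hydroxyl to eliminate.
- **No base equilibration after the Nef step:**
  - Ketone 18 is a β-alkoxy ketone (C4–C5–O1), so enolisation invites ring opening.
  - A 3,4-cis epimer could also close onto the C9 hydroxyl as a cis-fused hemiketal.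

**Step 1**
Reactants: 1 4-bromo-2,6-dimethoxyphenol
Product: 2 2-(benzyloxy)-5-bromo-1,3-dimethoxybenzene
Conditions: BnBr, K2CO3, DMF, rt
Reagents that add atoms: benzyl bromide, BrCc1ccccc1
Why: Williamson ether synthesis, in which the phenoxide displaces bromide from benzyl bromide (SN2) while the aryl bromide is inert.

**Step 2**
Reactants: 2 2-(benzyloxy)-5-bromo-1,3-dimethoxybenzene + 3 nitromethane (also the solvent)
Product: 4 2-(benzyloxy)-1,3-dimethoxy-5-(nitromethyl)benzene
Conditions: Pd2(dba)3 (cat.), XPhos (cat.), Cs2CO3, 4 Å MS, MeNO2, 50 °C; aq. NH4Cl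
Reagents that add atoms: none
Why: Palladium-catalysed cross-coupling of an aryl bromide with the nitromethane anion (α-arylation of a nitroalkane with a bulky biaryl phosphine) is established for electron-rich aryl bromides, the large excess of nitromethane suppresses a second arylation, and the benzyl ether is untouched.

**Step 3**
Reactants: 4 2-(benzyloxy)-1,3-dimethoxy-5-(nitromethyl)benzene + 5 (tert-butyldimethylsilyloxy)acetaldehyde
Product: 8 (E)-tert-butyl({3-[4-(benzyloxy)-3,5-dimethoxyphenyl]-3-nitroprop-2-en-1-yl}oxy)dimethylsilane, via nitro aldol 6 (not isolated), via nitro mesylate 7 (not isolated)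
Conditions: Et3N (0.2 equiv), CH2Cl2, 0 °C to rt; then MsCl, Et3N (2.5 equiv), −20 to 0 °C
Reagents that add atoms: none
Why: Henry reaction of the acidic benzylic nitronate with an activated α-alkoxy aldehyde, followed by mesylation and E1cB elimination that drains the reversible aldol step; the only free hydroxyl is the one to be lost, and low temperature limits γ-deprotonation and silyl migration.

**Step 4**
Reactants: 8 (E)-tert-butyl({3-[4-(benzyloxy)-3,5-dimethoxyphenyl]-3-nitroprop-2-en-1-yl}oxy)dimethylsilane
Product: 9 (E)-3-[4-(benzyloxy)-3,5-dimethoxyphenyl]-3-nitroprop-2-en-1-ol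
Conditions: aq. HF (48 %), MeCN, 0 °C; used promptly
Reagents that add atoms: none
Why: Acidic fluoride cleavage of a primary silyl ether, chosen because an acidic medium avoids the conjugate addition and deconjugation that basic fluoride would cause on the nitroalkene, while the benzyl ether is stable.

**Step 5**
Reactants: 10 coniferaldehyde, (E)-3-(4-hydroxy-3-methoxyphenyl)prop-2-enal
Product: 11 (E)-3-[4-(benzyloxy)-3-methoxyphenyl]prop-2-enal
Conditions: BnBr, K2CO3, DMF, rt
Reagents that add atoms: benzyl bromide, BrCc1ccccc1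
Why: Williamson ether synthesis on the vinylogously acidic phenol, which leaves the E-enal unchanged and removes the only competing O–H donor on this half.

**Step 6**
Reactants: 9 (E)-3-[4-(benzyloxy)-3,5-dimethoxyphenyl]-3-nitroprop-2-en-1-ol + 11 (E)-3-[4-(benzyloxy)-3-methoxyphenyl]prop-2-enal
Product: 14 (2S,3S,4R)-2-[4-(benzyloxy)-3-methoxyphenyl]-4-{[4-(benzyloxy)-3,5-dimethoxyphenyl](nitro)methyl}tetrahydrofuran-3-carbaldehyde, via iminium benzoate 12 (not isolated), via oxa-Michael enamine 13 (not isolated)
Conditions: (S)-α,α-diphenylprolinol TMS ether (20 mol %), PhCO2H (20 mol %), toluene (0.5 M), 0 °C to rt; 11 in slight excess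
Reagents that add atoms: none
Why: Amine and 11 condense to the E,s-trans iminium ion 12, the C5 hydroxyl of 9 adds reversibly to its β-carbon C2 to give enamine 13, and C3 of 13 then attacks nitroalkene carbon C4 irreversibly, after which protonation of the aryl-stabilised nitronate and hydrolysis release 14 and the catalyst. This is the aminocatalytic iminium–enamine oxa-Michael/Michael domino known for enals with γ-hydroxy enones (tetrahydrofurans) and with 2-(2-nitrovinyl)phenols (chromans), and its second half is the standard enamine-to-nitroalkene Michael addition. The one ring formed, O1–C2–C3–C4–C5, closes 5-exo-trig because the attacked C4=C7' bond stays outside the ring. C2 is controlled by the catalyst, whose CPh2(OTMS) arm covers the Re face of C2 so that oxygen enters from the Si face (2S); C3 is controlled by the same arm shielding the enamine, a sense that coincides with the less crowded 2,3-trans arrangement; C4 is controlled by the closure geometry, in which the large C(NO2)Ar terminus turns away from C9 (3,4-trans, the syn topicity usual for enamine/nitroalkene additions); C7' comes from unselective protonation and vanishes in step 8. The step needs conjugate instead of carbonyl addition of the alcohol and cross-reaction instead of self-addition of 9, and this is secured because every O-addition is reversible under the buffered conditions whereas only the intramolecular C3–C4 closure is a sink, because the single CH2 between O1 and C4 allows no other ring size, and because both phenols are benzylated so that the C5 hydroxyl is the only O–H donor.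

**Step 7**
Reactants: 14 (2S,3S,4R)-2-[4-(benzyloxy)-3-methoxyphenyl]-4-{[4-(benzyloxy)-3,5-dimethoxyphenyl](nitro)methyl}tetrahydrofuran-3-carbaldehyde
Product: 15 {(2S,3R,4R)-2-[4-(benzyloxy)-3-methoxyphenyl]-4-{[4-(benzyloxy)-3,5-dimethoxyphenyl](nitro)methyl}tetrahydrofuran-3-yl}methanol
Conditions: NaBH4, MeOH–CH2Cl2, −20 °C; aq. NH4Cl
Reagents that add atoms: none
Why: Chemoselective borohydride reduction of the aldehyde while C7' is still masked as a nitro group that borohydride does not touch, so no ketone competes; the low temperature and prompt use of 14 keep C3 intact, and once C9 is an alcohol neither retro-Michael nor retro-oxa-Michael cleavage is possible.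

**Step 8**
Reactants: 15 {(2S,3R,4R)-2-[4-(benzyloxy)-3-methoxyphenyl]-4-{[4-(benzyloxy)-3,5-dimethoxyphenyl](nitro)methyl}tetrahydrofuran-3-yl}methanol
Product: 18 [4-(benzyloxy)-3,5-dimethoxyphenyl]{(3S,4R,5S)-5-[4-(benzyloxy)-3-methoxyphenyl]-4-(hydroxymethyl)tetrahydrofuran-3-yl}methanone, via sodium nitronate 16 (not isolated), via N-H ketimine 17 (not isolated)
Conditions: NaOMe (1.1 equiv), MeOH, 0 °C; then aq. TiCl3 (4–5 equiv), NH4OAc buffer (pH 5–6), THF–H2O, 0 °C to rt
Reagents that add atoms: water, O
Why: Reductive Ti(III) variant of the Nef reaction, in which the pre-formed nitronate 16 is deoxygenated at nitrogen down to ketimine 17 and water hydrolyses it near neutrality, so that neither strong acid (ionisation of benzylic C2–O1) nor strong base (enolisation at C4) is present, the C4 configuration from step 6 is kept, and benzyl ethers and the primary alcohol are inert.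

**Step 9**
Reactants: 18 [4-(benzyloxy)-3,5-dimethoxyphenyl]{(3S,4R,5S)-5-[4-(benzyloxy)-3-methoxyphenyl]-4-(hydroxymethyl)tetrahydrofuran-3-yl}methanone
Product: 19 (4-hydroxy-3,5-dimethoxyphenyl)[(3S,4R,5S)-5-(4-hydroxy-3-methoxyphenyl)-4-(hydroxymethyl)tetrahydrofuran-3-yl]methanone (target; 2S,3R,4S in the route numbering)
Conditions: H2 (1 atm), 10 % Pd/C, EtOAc–EtOH, rt, stopped after two equivalents of H2
Reagents that add atoms: none
Why: Catalytic hydrogenolysis of two aryl benzyl ethers, which in a neutral solvent at 1 atm should be much faster than reduction of the donor-substituted aryl ketone or cleavage of the cyclic benzylic C2–O1 bond, and which touches no stereocentre.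

**Compound list**
1 | 4-bromo-2,6-dimethoxyphenol | COc1cc(Br)cc(OC)c1O | starting material
2 | 2-(benzyloxy)-5-bromo-1,3-dimethoxybenzene | COc1cc(Br)cc(OC)c1OCc1ccccc1 | intermediate
3 | nitromethane | C[N+](=O)[O-] | starting material
4 | 2-(benzyloxy)-1,3-dimethoxy-5-(nitromethyl)benzene | COc1cc(C[N+](=O)[O-])cc(OC)c1OCc1ccccc1 | intermediate
5 | (tert-butyldimethylsilyloxy)acetaldehyde | CC(C)(C)[Si](C)(C)OCC=O | starting material
6 | 3-[4-(benzyloxy)-3,5-dimethoxyphenyl]-1-[(tert-butyldimethylsilyl)oxy]-3-nitropropan-2-ol (racemic diastereomer mixture) | CC(C)(C)[Si](C)(C)OCC(O)C([N+](=O)[O-])c1cc(OC)c(OCc2ccccc2)c(OC)c1 | intermediate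
7 | methanesulfonate of 6 | CC(C)(C)[Si](C)(C)OCC(OS(C)(=O)=O)C([N+](=O)[O-])c1cc(OC)c(OCc2ccccc2)c(OC)c1 | intermediate
8 | (E)-tert-butyl({3-[4-(benzyloxy)-3,5-dimethoxyphenyl]-3-nitroprop-2-en-1-yl}oxy)dimethylsilane | CC(C)(C)[Si](C)(C)OC/C=C(/[N+](=O)[O-])c1cc(OC)c(OCc2ccccc2)c(OC)c1 | intermediate
9 | (E)-3-[4-(benzyloxy)-3,5-dimethoxyphenyl]-3-nitroprop-2-en-1-ol | OC/C=C(/[N+](=O)[O-])c1cc(OC)c(OCc2ccccc2)c(OC)c1 | intermediate
10 | coniferaldehyde | COc1cc(/C=C/C=O)ccc1O | starting material
11 | (E)-3-[4-(benzyloxy)-3-methoxyphenyl]prop-2-enal | COc1cc(/C=C/C=O)ccc1OCc1ccccc1 | intermediate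
12 | iminium benzoate from 11 and the (S)-catalyst | C[Si](C)(C)OC(c1ccccc1)(c1ccccc1)[C@@H]1CCC[N+]1=C/C=C/c1ccc(OCc2ccccc2)c(OC)c1.[O-]C(=O)c1ccccc1 | intermediate
13 | E-enamine formed by oxa-Michael addition of 9 to 12 (C2 S) | C[Si](C)(C)OC(c1ccccc1)(c1ccccc1)[C@@H]1CCCN1/C=C/[C@H](OC/C=C(/[N+](=O)[O-])c1cc(OC)c(OCc2ccccc2)c(OC)c1)c1ccc(OCc2ccccc2)c(OC)c1 | intermediate
14 | (2S,3S,4R)-2-[4-(benzyloxy)-3-methoxyphenyl]-4-{[4-(benzyloxy)-3,5-dimethoxyphenyl](nitro)methyl}tetrahydrofuran-3-carbaldehyde (C7' epimers) | COc1cc([C@H]2OC[C@@H](C([N+](=O)[O-])c3cc(OC)c(OCc4ccccc4)c(OC)c3)[C@@H]2C=O)ccc1OCc1ccccc1 | intermediate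
15 | {(2S,3R,4R)-2-[4-(benzyloxy)-3-methoxyphenyl]-4-{[4-(benzyloxy)-3,5-dimethoxyphenyl](nitro)methyl}tetrahydrofuran-3-yl}methanol (C7' epimers) | COc1cc([C@H]2OC[C@@H](C([N+](=O)[O-])c3cc(OC)c(OCc4ccccc4)c(OC)c3)[C@@H]2CO)ccc1OCc1ccccc1 | intermediate
16 | sodium nitronate of 15 | COc1cc([C@H]2OC[C@@H](C(=[N+]([O-])[O-])c3cc(OC)c(OCc4ccccc4)c(OC)c3)[C@@H]2CO)ccc1OCc1ccccc1.[Na+] | intermediate
17 | N-H ketimine at C7' (ring configured as in 15) | COc1cc([C@H]2OC[C@@H](C(=N)c3cc(OC)c(OCc4ccccc4)c(OC)c3)[C@@H]2CO)ccc1OCc1ccccc1 | intermediate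
18 | [4-(benzyloxy)-3,5-dimethoxyphenyl]{(3S,4R,5S)-5-[4-(benzyloxy)-3-methoxyphenyl]-4-(hydroxymethyl)tetrahydrofuran-3-yl}methanone | COc1cc([C@H]2OC[C@@H](C(=O)c3cc(OC)c(OCc4ccccc4)c(OC)c3)[C@@H]2CO)ccc1OCc1ccccc1 | intermediate
19 | (4-hydroxy-3,5-dimethoxyphenyl)[(3S,4R,5S)-5-(4-hydroxy-3-methoxyphenyl)-4-(hydroxymethyl)tetrahydrofuran-3-yl]methanone | COc1cc([C@H]2OC[C@@H](C(=O)c3cc(OC)c(O)c(OC)c3)[C@@H]2CO)ccc1O | target

**Total steps:** 9. **Longest linear sequence:** 8 (steps 1–4 and 6–9).

**Steps most likely to fail**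

1. **Step 6.**
   - **What may go wrong:**
     - The reaction type is established, but this pairing of partners is undocumented.
     - The oxa-Michael pre-equilibrium may lie far on the side of the components, because a primary alcohol is a weak donor and the p-alkoxy iminium ion a weak acceptor.
     - Meanwhile the amine may isomerise or oligomerise the hydroxy nitroalkene, or be tied up by aza-Michael addition.
     - Weak 3,4-diastereocontrol in the closure is the second possibility.
   - **Fallback, from 11 and 8, back at 15:** C3–C4 is made first by intermolecular enamine catalysis and O1–C2 last by benzylic oxidation.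
     - Organocatalytic transfer hydrogenation of 11 (Hantzsch ester, cat. dibenzylammonium trifluoroacetate, THF) should give 3-[4-(benzyloxy)-3-methoxyphenyl]propanal F1.
     - Michael addition of F1 to 8 with the same (S)-catalyst (4-nitrophenol co-catalyst, toluene) should give the syn adduct (2R,3R)-2-[4-(benzyloxy)-3-methoxybenzyl]-3-{[4-(benzyloxy)-3,5-dimethoxyphenyl](nitro)methyl}-4-[(tert-butyldimethylsilyl)oxy]butanal F2. Its syn relationship corresponds to 3,4-trans in the ring.
     - NaBH4 should give the corresponding butan-1-ol F3.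
     - Aqueous HF should free the C5 hydroxyl to give (2R,3R)-2-[4-(benzyloxy)-3-methoxybenzyl]-3-{[4-(benzyloxy)-3,5-dimethoxyphenyl](nitro)methyl}butane-1,4-diol F4.
     - DDQ (1 equiv, CH2Cl2) should abstract hydride from the p-alkoxybenzylic C2. Only the C5 hydroxyl can trap the cation in a five-membered ring, trans to C9, which leads to 15.

2. **Step 3.**
   - **What may go wrong:**
     - The aryl-stabilised nitronate may add sluggishly and reversibly, so that retro-Henry cleavage competes with mesylation.
     - Excess amine base may move the new double bond out of conjugation by γ-deprotonation, or shift the silyl group to the neighbouring oxygen.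
   - **Fallback, from 4 and 5, back at 8:** the aldehyde is replaced by its imine, the leaving group by an amine, and the medium by acid.
     - Condensation of 5 with butan-1-amine (MgSO4, CH2Cl2) should give N-butyl-2-[(tert-butyldimethylsilyl)oxy]ethan-1-imine F5.
     - With 4 in glacial acetic acid at rt this should give the aza-Henry adduct N-butyl-1-[4-(benzyloxy)-3,5-dimethoxyphenyl]-3-[(tert-butyldimethylsilyl)oxy]-1-nitropropan-2-amine F6.
     - F6 loses butylamine in the same medium to give 8. This is the Knoevenagel-type condensation classically used for α-nitrostilbenes.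

3. **Step 8.**
   - **What may go wrong:**
     - N–O reduction may stall at the oxime stage on this hindered aryl alkyl system.
     - Slow hydrolysis may allow imine–enamine tautomerism to erode C4, with the cis epimer withdrawn by hemiketal closure onto the C9 hydroxyl.
   - **Fallback, from 15, back at 18:** nitrogen is reduced fully and then removed by transamination.
     - NiCl2·6H2O/NaBH4 (MeOH, 0 °C) should give the primary amine {(2S,3R,4R)-4-{amino[4-(benzyloxy)-3,5-dimethoxyphenyl]methyl}-2-[4-(benzyloxy)-3-methoxyphenyl]tetrahydrofuran-3-yl}methanol F7.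
     - Condensation with 3,5-di-tert-butyl-1,2-benzoquinone (MeOH–THF, rt) and the ensuing prototropic shift should give the N-(3,5-di-tert-butyl-2-hydroxyphenyl) ketimine of 18 F8.
     - Aqueous oxalic acid (pH about 3) should hydrolyse F8 to 18.

**Further compounds**
F1 | step 6 | 3-[4-(benzyloxy)-3-methoxyphenyl]propanal | COc1cc(CCC=O)ccc1OCc1ccccc1
F2 | step 6 | (2R,3R)-2-[4-(benzyloxy)-3-methoxybenzyl]-3-{[4-(benzyloxy)-3,5-dimethoxyphenyl](nitro)methyl}-4-[(tert-butyldimethylsilyl)oxy]butanal | O=C[C@H](Cc1ccc(OCc2ccccc2)c(OC)c1)[C@@H](CO[Si](C)(C)C(C)(C)C)C([N+](=O)[O-])c1cc(OC)c(OCc2ccccc2)c(OC)c1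
F3 | step 6 | (2R,3R)-2-[4-(benzyloxy)-3-methoxybenzyl]-3-{[4-(benzyloxy)-3,5-dimethoxyphenyl](nitro)methyl}-4-[(tert-butyldimethylsilyl)oxy]butan-1-ol | OC[C@H](Cc1ccc(OCc2ccccc2)c(OC)c1)[C@@H](CO[Si](C)(C)C(C)(C)C)C([N+](=O)[O-])c1cc(OC)c(OCc2ccccc2)c(OC)c1
F4 | step 6 | (2R,3R)-2-[4-(benzyloxy)-3-methoxybenzyl]-3-{[4-(benzyloxy)-3,5-dimethoxyphenyl](nitro)methyl}butane-1,4-diol | OC[C@H](Cc1ccc(OCc2ccccc2)c(OC)c1)[C@@H](CO)C([N+](=O)[O-])c1cc(OC)c(OCc2ccccc2)c(OC)c1
F5 | step 3 | N-butyl-2-[(tert-butyldimethylsilyl)oxy]ethan-1-imine | CCCC/N=C/CO[Si](C)(C)C(C)(C)C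
F6 | step 3 | N-butyl-1-[4-(benzyloxy)-3,5-dimethoxyphenyl]-3-[(tert-butyldimethylsilyl)oxy]-1-nitropropan-2-amine | CCCCNC(CO[Si](C)(C)C(C)(C)C)C([N+](=O)[O-])c1cc(OC)c(OCc2ccccc2)c(OC)c1
F7 | step 8 | {(2S,3R,4R)-4-{amino[4-(benzyloxy)-3,5-dimethoxyphenyl]methyl}-2-[4-(benzyloxy)-3-methoxyphenyl]tetrahydrofuran-3-yl}methanol | COc1cc([C@H]2OC[C@@H](C(N)c3cc(OC)c(OCc4ccccc4)c(OC)c3)[C@@H]2CO)ccc1OCc1ccccc1
F8 | step 8 | N-(3,5-di-tert-butyl-2-hydroxyphenyl) ketimine of 18 | COc1cc([C@H]2OC[C@@H](C(=Nc3cc(C(C)(C)C)cc(C(C)(C)C)c3O)c3cc(OC)c(OCc4ccccc4)c(OC)c3)[C@@H]2CO)ccc1OCc1ccccc1
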